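**Plan**

- Retrosynthesis: after removing the sulfate, the acetate and the phenol protection, ring A (a 2,4-dihydroxy-6-alkylbenzoate) is taken back to its dihydro form, a 2,4-dioxocyclohexane-1-carboxylate. That ring is cut at C1–C6 and C3–C4: C1–C3 plus the ester carbon are an acetoacetate, and C4–C6 plus the side chain are a 2-enoate.
- Both halves reduce to one building block, (S)-undec-10-en-4-ol, by cutting the aryl–CH2 bond of ring B and the C3–C4 bond of the enoate (two B-alkyl Suzuki couplings), and then the C4–C5 bond of the carbinol (epoxide opening).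
- Forward: the alkenol is coupled to the ring B bromide and acetoacetylated; its silyl ether is coupled to an iodoacrylate; the annulation joins the two chains with the hindered ester already in place. Ring B is bought as 5-bromoresorcinol; ring A arises last, by dehydrogenation of the annulation product.
- End game: benzylation of ring A, silyl ether to acetate, acetal cleavage, sulfation, hydrogenolysis.
- Stereochemistry: both (S)-carbinol centres come from (S)-propyloxirane and are never touched; the two ring stereocentres made in the annulation vanish on aromatisation.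

Key step: step 8

Assumption: the aryl sulfate is carried as its sodium salt from step 14 on and is released as the hydrogen sulfate, the form drawn for the target, only in the cold work-up of the last step.

**Route**

Step 1
Reactants: 1 6-bromohex-1-ene; 2 (S)-propyloxirane
Product: 4 (S)-undec-10-en-4-ol, via hex-5-enylmagnesium bromide 3 (not isolated)
Conditions: Mg, THF, 40 °C; then CuI (10 mol%), 2, THF, −30 → 0 °C; then 1 M HCl
Reagents that add atoms: none
Why: Copper-catalysed Grignard opening of a terminal epoxide is an SN2 attack at the unsubstituted carbon, so the C–O stereocentre of 2 should pass unchanged into 4 as the (S)-carbinol.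

Step 2
Reactants: 5 5-bromobenzene-1,3-diol
Product: 6 3-(benzyloxy)-5-bromophenol
Conditions: BnBr (1.0 equiv), K2CO3, acetone, reflux
Reagents that add atoms: benzyl bromide, BrCc1ccccc1
Why: Williamson etherification with one equivalent of halide should give the monoether of the symmetrical diol as the main component of a statistical mixture, from which diether and recovered diol are separated and the diol recycled.

Step 3
Reactants: 6 3-(benzyloxy)-5-bromophenol
Product: 7 1-(benzyloxy)-3-bromo-5-(methoxymethoxy)benzene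
Conditions: MOMCl, iPr2NEt, CH2Cl2, 0 °C → rt
Reagents that add atoms: chloromethyl methyl ether, COCCl
Why: Amine-mediated O-alkylation of the remaining phenol (acetal formation) should leave ring B with two ethers that can later be cleaved independently.

Step 4
Reactants: 4 (S)-undec-10-en-4-ol; 7 1-(benzyloxy)-3-bromo-5-(methoxymethoxy)benzene
Product: 9 (S)-11-[3-(benzyloxy)-5-(methoxymethoxy)phenyl]undecan-4-ol, via bis-9-BBN adduct 8 (not isolated)
Conditions: 9-BBN (2.2 equiv), THF, 0 °C → rt; then 7, PdCl2(dppf) (5 mol%), aq. K3PO4, THF/DMF, 60 °C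
Reagents that add atoms: none
Why: Anti-Markovnikov hydroboration of the terminal alkene (the second equivalent of borane being taken up by the hydroxyl as a borinate that the aqueous base hydrolyses) followed by B-alkyl Suzuki–Miyaura coupling should form the aryl–CH2 bond without touching the carbinol centre.

Step 5
Reactants: 9 (S)-11-[3-(benzyloxy)-5-(methoxymethoxy)phenyl]undecan-4-ol; 10 2,2,6-trimethyl-4H-1,3-dioxin-4-one
Product: 12 (S)-11-[3-(benzyloxy)-5-(methoxymethoxy)phenyl]undecan-4-yl 3-oxobutanoate, via acetylketene 11 (not isolated)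
Conditions: 10 (1.5 equiv), toluene, 110 °C, acetone distilled off
Reagents that add atoms: none
Why: Thermal retro-hetero-Diels–Alder cleavage of the dioxinone releases acetylketene, which the secondary alcohol should trap under neutral conditions to give the acetoacetate (acetoacetylation at oxygen, retention at carbon).

Step 6
Reactants: 4 (S)-undec-10-en-4-ol
Product: 13 (S)-tert-butyldimethyl(undec-10-en-4-yloxy)silane
Conditions: TBSCl, imidazole, DMF, rt
Reagents that add atoms: tert-butyldimethylsilyl chloride, CC(C)(C)[Si](C)(C)Cl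
Why: Imidazole-promoted silylation of the secondary alcohol should give an ether that withstands borane, palladium and alkoxide chemistry and is removed later by fluoride.

Step 7
Reactants: 13 (S)-tert-butyldimethyl(undec-10-en-4-yloxy)silane; 14 methyl (E)-3-iodoacrylate
Product: 16 methyl (S,E)-11-(tert-butyldimethylsilyloxy)tetradec-2-enoate, via B-alkyl-9-BBN adduct 15 (not isolated)
Conditions: 9-BBN, THF, rt; then 14, PdCl2(dppf) (5 mol%), AsPh3, aq. K3PO4, DMF, rt
Reagents that add atoms: none
Why: Hydroboration and B-alkyl Suzuki–Miyaura coupling with the β-iodoacrylate, which proceeds with retention of the alkene geometry, should add the three-carbon (E)-enoate unit in one operation.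

Step 8
Reactants: 12 (S)-11-[3-(benzyloxy)-5-(methoxymethoxy)phenyl]undecan-4-yl 3-oxobutanoate; 16 methyl (S,E)-11-(tert-butyldimethylsilyloxy)tetradec-2-enoate
Product: 18 (S)-11-[3-(benzyloxy)-5-(methoxymethoxy)phenyl]undecan-4-yl 6-[(S)-8-(tert-butyldimethylsilyloxy)undecyl]-2,4-dioxocyclohexane-1-carboxylate, via Michael adduct 17 (not isolated)
Conditions: KOtBu (1.1 equiv), 16 (1.2 equiv), tBuOH/THF, rt → 70 °C; then cold 0.5 M HCl to pH 4
Reagents that add atoms: none
Why: The potassium enolate of 12 should add through its central carbon to the β-carbon of 16 (Michael addition, the C1–C6 bond of the future ring A), and under the equilibrating alkoxide conditions the methyl ketone of adduct 17 is enolised and attacks the methyl ester with loss of methoxide (Claisen condensation of the Dieckmann type, the C3–C4 bond). This is the classical acetoacetate–enoate annulation to dihydroresorcylates, run with KOtBu in tBuOH as is done for tert-butyl esters so that no small alkoxide is present in quantity. The ring closes in the 6-(enolendo)-exo-trig mode, and it is the only closure open to 17 because every other enolate–carbonyl pairing would give a four-membered ring. The two new ring stereocentres (C1 and C6) are not controlled, C1 being epimerisable and both being erased in step 9, while the two carbinol centres lie far from any enolisable position. The step needs 1,4-addition through carbon and survival of the secondary ester: the soft, doubly stabilised enolate should secure the first, and the second is favoured because the expelled methoxide is consumed at once in deprotonating the acidic dione, which rests as a stabilised enolate with a deactivated ester carbonyl.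

Step 9
Reactants: 18 the dione ester from step 8
Product: 19 (S)-11-[3-(benzyloxy)-5-(methoxymethoxy)phenyl]undecan-4-yl 2,4-dihydroxy-6-[(S)-8-(tert-butyldimethylsilyloxy)undecyl]benzoate
Conditions: Pd(OCOCF3)2 (10 mol%), 2-(dimethylamino)pyridine (20 mol%), TsOH·H2O (20 mol%), O2 (1 atm), DMSO, 80 °C
Reagents that add atoms: none
Why: In this palladium-catalysed aerobic dehydrogenation of a cyclohexanone to a phenol, a divalent palladium enolate should undergo β-hydride elimination towards C6 and the resulting cyclohexenedione tautomerise to the resorcylate; one desaturation suffices at the dione level, and the pyridinium tosylate buffer with O2 as oxidant avoids both strong acid and the electrophilic halogen that would attack ring B.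

Step 10
Reactants: 19 the resorcylate from step 9
Product: 20 (S)-11-[3-(benzyloxy)-5-(methoxymethoxy)phenyl]undecan-4-yl 2,4-bis(benzyloxy)-6-[(S)-8-(tert-butyldimethylsilyloxy)undecyl]benzoate
Conditions: BnBr (3 equiv), K2CO3, Bu4NI (cat.), DMF, 60 °C
Reagents that add atoms: benzyl bromide, BrCc1ccccc1
Why: Williamson benzylation should mask both ring A phenols for the later sulfation, the hydrogen-bonded 2-hydroxyl needing the warm carbonate/DMF conditions, while the hindered benzoate and the silyl ether are inert.

Step 11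
Reactants: 20 the bis(benzyl) ether from step 10
Product: 21 (S)-11-[3-(benzyloxy)-5-(methoxymethoxy)phenyl]undecan-4-yl 2,4-bis(benzyloxy)-6-[(S)-8-hydroxyundecyl]benzoate
Conditions: HF·pyridine, pyridine/THF, 0 °C → rt
Reagents that add atoms: none
Why: Fluoride-driven cleavage of the Si–O bond with buffered HF·pyridine should free the secondary alcohol without affecting the methoxymethyl acetal, the benzyl ethers or the hindered ester.

Step 12
Reactants: 21 the secondary alcohol from step 11
Product: 22 (S)-11-[3-(benzyloxy)-5-(methoxymethoxy)phenyl]undecan-4-yl 6-[(S)-8-acetoxyundecyl]-2,4-bis(benzyloxy)benzoate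
Conditions: Ac2O, pyridine, DMAP (cat.), CH2Cl2, rt
Reagents that add atoms: acetic anhydride, CC(=O)OC(C)=O
Why: DMAP-catalysed acylation of the only free hydroxyl should install the acetate with retention at the carbinol carbon.

Step 13
Reactants: 22 the acetate from step 12
Product: 23 (S)-11-[3-(benzyloxy)-5-hydroxyphenyl]undecan-4-yl 6-[(S)-8-acetoxyundecyl]-2,4-bis(benzyloxy)benzoate
Conditions: ZnBr2 (1 equiv), n-PrSH (2 equiv), CH2Cl2, 0 °C
Reagents that add atoms: none
Why: Lewis acid activation of the acetal by ZnBr2 and capture of the methoxymethyl cation by the soft thiol should cleave the aryl methoxymethyl ether within minutes, under conditions that leave the acetate, the benzoate and the benzyl ethers intact.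

Step 14
Reactants: 23 the ring B phenol from step 13
Product: 25 sodium 3-[(S)-8-({6-[(S)-8-acetoxyundecyl]-2,4-bis(benzyloxy)benzoyl}oxy)undecyl]-5-(benzyloxy)phenyl sulfate, via pyridinium aryl sulfate 24 (not isolated)
Conditions: SO3·pyridine (5 equiv), pyridine, 40 °C; then aq. NaHCO3
Reagents that add atoms: sulfur trioxide–pyridine complex, O=S(=O)([O-])[n+]1ccccc1; sodium hydrogen carbonate, [Na+].OC([O-])=O
Why: O-Sulfonation by the sulfur trioxide–amine complex should convert the single free phenol into the aryl sulfate monoester, every other hydroxyl being blocked, and cation exchange gives the stable sodium salt.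

Step 15
Reactants: 25 the sodium aryl sulfate from step 14
Product: 27 Integracin D, via integracin D sodium salt 26 (not isolated)
Conditions: H2 (1 atm), 10% Pd/C, MeOH/EtOAc, rt; then HCl (1.0 equiv), 0 °C, C18 desalting
Reagents that add atoms: none
Why: Catalytic hydrogenolysis should cleave the three benzyl aryl ethers while the aryl sulfate salt, the alkyl acetate and the non-benzylic benzoate are inert to H2 over palladium, and one equivalent of acid in the cold converts the salt into the hydrogen sulfate.

**Compound list**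

1 | 6-bromohex-1-ene | C=CCCCCBr | starting material
2 | (S)-propyloxirane | CCC[C@H]1CO1 | starting material
3 | hex-5-enylmagnesium bromide (formed in the flask) | C=CCCCC[Mg]Br | intermediate
4 | (S)-undec-10-en-4-ol | CCC[C@H](O)CCCCCC=C | intermediate
5 | 5-bromobenzene-1,3-diol | Oc1cc(O)cc(Br)c1 | starting material
6 | 3-(benzyloxy)-5-bromophenol | Oc1cc(Br)cc(OCc2ccccc2)c1 | intermediate
7 | 1-(benzyloxy)-3-bromo-5-(methoxymethoxy)benzene | COCOc1cc(Br)cc(OCc2ccccc2)c1 | intermediate
8 | (S)-9-[8-(9-borabicyclo[3.3.1]nonan-9-yloxy)undecyl]-9-borabicyclo[3.3.1]nonane (formed in the flask) | CCC[C@H](OB1C2CCCC1CCC2)CCCCCCCB1C2CCCC1CCC2 | intermediate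
9 | (S)-11-[3-(benzyloxy)-5-(methoxymethoxy)phenyl]undecan-4-ol | CCC[C@H](O)CCCCCCCc1cc(OCc2ccccc2)cc(OCOC)c1 | intermediate
10 | 2,2,6-trimethyl-4H-1,3-dioxin-4-one | CC1=CC(=O)OC(C)(C)O1 | starting material
11 | acetylketene (formed in the flask) | CC(=O)C=C=O | intermediate
12 | (S)-11-[3-(benzyloxy)-5-(methoxymethoxy)phenyl]undecan-4-yl 3-oxobutanoate | CC(=O)CC(=O)O[C@@H](CCC)CCCCCCCc1cc(OCc2ccccc2)cc(OCOC)c1 | intermediate
13 | (S)-tert-butyldimethyl(undec-10-en-4-yloxy)silane | CCC[C@H](O[Si](C)(C)C(C)(C)C)CCCCCC=C | intermediate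
14 | methyl (E)-3-iodoacrylate | COC(=O)/C=C/I | starting material
15 | (S)-9-[8-(tert-butyldimethylsilyloxy)undecyl]-9-borabicyclo[3.3.1]nonane (formed in the flask) | CCC[C@H](O[Si](C)(C)C(C)(C)C)CCCCCCCB1C2CCCC1CCC2 | intermediate
16 | methyl (S,E)-11-(tert-butyldimethylsilyloxy)tetradec-2-enoate | CCC[C@@H](CCCCCCC/C=C/C(=O)OC)O[Si](C)(C)C(C)(C)C | intermediate
17 | 1-[(S)-11-[3-(benzyloxy)-5-(methoxymethoxy)phenyl]undecan-4-yl] 5-methyl 2-acetyl-3-[(S)-8-(tert-butyldimethylsilyloxy)undecyl]pentanedioate, mixture at C2 and C3 (formed in the flask) | CCC[C@@H](CCCCCCCC(CC(=O)OC)C(C(C)=O)C(=O)O[C@@H](CCC)CCCCCCCc1cc(OCc2ccccc2)cc(OCOC)c1)O[Si](C)(C)C(C)(C)C | intermediate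
18 | (S)-11-[3-(benzyloxy)-5-(methoxymethoxy)phenyl]undecan-4-yl 6-[(S)-8-(tert-butyldimethylsilyloxy)undecyl]-2,4-dioxocyclohexane-1-carboxylate, mixture at ring C1 and C6 | CCC[C@@H](CCCCCCCC1CC(=O)CC(=O)C1C(=O)O[C@@H](CCC)CCCCCCCc1cc(OCc2ccccc2)cc(OCOC)c1)O[Si](C)(C)C(C)(C)C | intermediate
19 | (S)-11-[3-(benzyloxy)-5-(methoxymethoxy)phenyl]undecan-4-yl 2,4-dihydroxy-6-[(S)-8-(tert-butyldimethylsilyloxy)undecyl]benzoate | CCC[C@@H](CCCCCCCc1cc(O)cc(O)c1C(=O)O[C@@H](CCC)CCCCCCCc1cc(OCc2ccccc2)cc(OCOC)c1)O[Si](C)(C)C(C)(C)C | intermediate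
20 | (S)-11-[3-(benzyloxy)-5-(methoxymethoxy)phenyl]undecan-4-yl 2,4-bis(benzyloxy)-6-[(S)-8-(tert-butyldimethylsilyloxy)undecyl]benzoate | CCC[C@@H](CCCCCCCc1cc(OCc2ccccc2)cc(OCc2ccccc2)c1C(=O)O[C@@H](CCC)CCCCCCCc1cc(OCc2ccccc2)cc(OCOC)c1)O[Si](C)(C)C(C)(C)C | intermediate
21 | (S)-11-[3-(benzyloxy)-5-(methoxymethoxy)phenyl]undecan-4-yl 2,4-bis(benzyloxy)-6-[(S)-8-hydroxyundecyl]benzoate | CCC[C@@H](CCCCCCCc1cc(OCc2ccccc2)cc(OCc2ccccc2)c1C(=O)O[C@@H](CCC)CCCCCCCc1cc(OCc2ccccc2)cc(OCOC)c1)O | intermediate
22 | (S)-11-[3-(benzyloxy)-5-(methoxymethoxy)phenyl]undecan-4-yl 6-[(S)-8-acetoxyundecyl]-2,4-bis(benzyloxy)benzoate | CCC[C@@H](CCCCCCCc1cc(OCc2ccccc2)cc(OCc2ccccc2)c1C(=O)O[C@@H](CCC)CCCCCCCc1cc(OCc2ccccc2)cc(OCOC)c1)OC(C)=O | intermediate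
23 | (S)-11-[3-(benzyloxy)-5-hydroxyphenyl]undecan-4-yl 6-[(S)-8-acetoxyundecyl]-2,4-bis(benzyloxy)benzoate | CCC[C@@H](CCCCCCCc1cc(OCc2ccccc2)cc(OCc2ccccc2)c1C(=O)O[C@@H](CCC)CCCCCCCc1cc(OCc2ccccc2)cc(O)c1)OC(C)=O | intermediate
24 | pyridinium 3-[(S)-8-({6-[(S)-8-acetoxyundecyl]-2,4-bis(benzyloxy)benzoyl}oxy)undecyl]-5-(benzyloxy)phenyl sulfate (formed in the flask) | CCC[C@@H](CCCCCCCc1cc(OCc2ccccc2)cc(OCc2ccccc2)c1C(=O)O[C@@H](CCC)CCCCCCCc1cc(OCc2ccccc2)cc(OS(=O)(=O)[O-])c1)OC(C)=O.c1cc[nH+]cc1 | intermediate
25 | sodium 3-[(S)-8-({6-[(S)-8-acetoxyundecyl]-2,4-bis(benzyloxy)benzoyl}oxy)undecyl]-5-(benzyloxy)phenyl sulfate | CCC[C@@H](CCCCCCCc1cc(OCc2ccccc2)cc(OCc2ccccc2)c1C(=O)O[C@@H](CCC)CCCCCCCc1cc(OCc2ccccc2)cc(OS(=O)(=O)[O-])c1)OC(C)=O.[Na+] | intermediate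
26 | integracin D sodium salt, sodium 3-[(S)-8-({6-[(S)-8-acetoxyundecyl]-2,4-dihydroxybenzoyl}oxy)undecyl]-5-hydroxyphenyl sulfate (formed in the flask) | CCC[C@@H](CCCCCCCc1cc(O)cc(O)c1C(=O)O[C@@H](CCC)CCCCCCCc1cc(O)cc(OS(=O)(=O)[O-])c1)OC(C)=O.[Na+] | intermediate
27 | Integracin D, 3-[(S)-8-({6-[(S)-8-acetoxyundecyl]-2,4-dihydroxybenzoyl}oxy)undecyl]-5-hydroxyphenyl hydrogen sulfate | CCC[C@@H](CCCCCCCc1cc(O)cc(O)c1C(=O)O[C@@H](CCC)CCCCCCCc1cc(O)cc(OS(=O)(=O)O)c1)OC(C)=O | target

**Step count and risks**

Total steps: 15. Longest linear sequence: 12 steps (from 5 through steps 2, 3, 4, 5, 8, 9, 10, 11, 12, 13, 14, 15).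

Steps most likely to fail:

1. Step 8. The addition of the stabilised enolate to the β-alkyl enoate may be slow and reversible, and over a long reaction time deconjugation of the enoate or ester exchange by the released methoxide may consume the valuable secondary ester before the ring closes. The fallback builds the ring on a disposable ester and attaches the carbinol afterwards. It sets out from 16: annulation with commercial tert-butyl acetoacetate under the same KOtBu/tBuOH conditions should give tert-butyl 6-[(S)-8-(tert-butyldimethylsilyloxy)undecyl]-2,4-dioxocyclohexane-1-carboxylate F1. Heating F1 with carbinol 9 in toluene at 110 °C should expel tert-butanol to give the α-oxoketene 6-[(S)-8-(tert-butyldimethylsilyloxy)undecyl]-2-(oxomethylidene)cyclohexane-1,3-dione F2, which 9 traps; the route is rejoined at 18.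

2. Step 9. The catalyst may collapse to palladium black before conversion is complete, or the warm, weakly acidic medium may start to cleave the methoxymethyl acetal. The fallback replaces catalytic dehydrogenation by halogenation and dehydrohalogenation. It sets out from 18: N-bromosuccinimide (1.0 equiv, THF, −78 → 0 °C) should brominate the enolised dione at C3 much faster than ring B, giving (S)-11-[3-(benzyloxy)-5-(methoxymethoxy)phenyl]undecan-4-yl 3-bromo-6-[(S)-8-(tert-butyldimethylsilyloxy)undecyl]-2,4-dioxocyclohexane-1-carboxylate F3. Triethylamine then promotes enolisation towards C5 and 1,4-elimination of HBr, and tautomerisation returns the route at 19.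

3. Step 15. Hydrogenolysis may be slow or incomplete because the amphiphilic sulfate salt aggregates or binds to the catalyst surface, and long reaction or repeated handling of the salt may solvolyse the sulfate. The fallback keeps the sulfate neutral until a single reductive unmasking. It sets out from 23: 2,2,2-trichloroethyl chlorosulfate (Et3N, DMAP, THF) should give the chromatographable diester 3-[(S)-8-({6-[(S)-8-acetoxyundecyl]-2,4-bis(benzyloxy)benzoyl}oxy)undecyl]-5-(benzyloxy)phenyl 2,2,2-trichloroethyl sulfate F4. Pd/C with HCO2NH4 in MeOH should then remove the trichloroethyl group reductively and the three benzyl ethers by transfer hydrogenolysis, giving integracin D ammonium salt F5; cold acidification as in step 15 returns the route at 27.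

**Further compounds**

F1 | step 8 | tert-butyl 6-[(S)-8-(tert-butyldimethylsilyloxy)undecyl]-2,4-dioxocyclohexane-1-carboxylate | CCC[C@@H](CCCCCCCC1CC(=O)CC(=O)C1C(=O)OC(C)(C)C)O[Si](C)(C)C(C)(C)C
F2 | step 8 | 6-[(S)-8-(tert-butyldimethylsilyloxy)undecyl]-2-(oxomethylidene)cyclohexane-1,3-dione | CCC[C@@H](CCCCCCCC1CC(=O)CC(=O)C1=C=O)O[Si](C)(C)C(C)(C)C
F3 | step 9 | (S)-11-[3-(benzyloxy)-5-(methoxymethoxy)phenyl]undecan-4-yl 3-bromo-6-[(S)-8-(tert-butyldimethylsilyloxy)undecyl]-2,4-dioxocyclohexane-1-carboxylate | CCC[C@@H](CCCCCCCC1CC(=O)C(Br)C(=O)C1C(=O)O[C@@H](CCC)CCCCCCCc1cc(OCc2ccccc2)cc(OCOC)c1)O[Si](C)(C)C(C)(C)C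
F4 | step 15 | 3-[(S)-8-({6-[(S)-8-acetoxyundecyl]-2,4-bis(benzyloxy)benzoyl}oxy)undecyl]-5-(benzyloxy)phenyl 2,2,2-trichloroethyl sulfate | CCC[C@@H](CCCCCCCc1cc(OCc2ccccc2)cc(OCc2ccccc2)c1C(=O)O[C@@H](CCC)CCCCCCCc1cc(OCc2ccccc2)cc(OS(=O)(=O)OCC(Cl)(Cl)Cl)c1)OC(C)=O
F5 | step 15 | integracin D ammonium salt | CCC[C@@H](CCCCCCCc1cc(O)cc(O)c1C(=O)O[C@@H](CCC)CCCCCCCc1cc(O)cc(OS(=O)(=O)[O-])c1)OC(C)=O.[NH4+]
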